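All constants are those of an exercise; the result is computed.

E lasts 10.0 s on average, far shorter than the 40 s run, so E at the end remembers the last stretch of J and not the whole history.

| flask | J | X | time | remark |
|---|---|---|---|---|
| Saturday's | 20 mM (fed, over 40.0 s) | 10.0 mM | 40 s | all but J at the start; J goes in evenly over 40.0 s, the run ends at 40 s |
| Wednesday's | 20 mM | 10.0 mM | 40 s | plug flow through a tube for 40 s, no back-mixing |
| Thursday's | 20 mM | 10.0 mM |  | a single well-mixed tank run continuously and read at steady state, 40 s in it on average |
| Tuesday's | 20 mM | 10.0 mM | 40 s | everything together in a closed stirred flask, run for 40 s |

    E → L (k1 = 0.10 s⁻¹)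
    J + X → J.X (k2 = 120 M⁻¹ s⁻¹)
    J + J2 → J.J2 (k3 = 0.62 M⁻¹ s⁻¹)
    2 J → J2 (k4 = 3.0 M⁻¹ s⁻¹)
    J → E (k5 = 0.070 s⁻¹)

- percentages count the J that a species holds: one J2 counts as two
- percentages count the J that a species holds: one J.J2 counts as three
- a step written with two of one species runs at k times the square of its concentration and takes two of it each time
- the stated concentrations are those of everything mixed, before any reaction; amounts are the same in each set-up
- the feed brings no volume worth counting
- run time (Saturday's): 40 s

- the set-up with the highest amount of E at the outlet or at the end, in percent of the J put in ("none" if the first two lie within 2 percentage points) (Saturday's / Wednesday's / Thursday's / Tuesday's / none)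
- amount of E at the outlet or at the end, in percent of the J put in, Saturday's
- amount of E at the outlet or at the end, in percent of the J put in, Wednesday's
- amount of E at the outlet or at the end, in percent of the J put in, Thursday's
- amount of E at the outlet or at the end, in percent of the J put in, Tuesday's

E obeys a first-order lag: it is made at 0.070 s⁻¹ times J and lost at 0.10 s⁻¹ times E. J held steady therefore carries E at the holding ratio g = 0.700, the E standing per unit of J, and a moving J can be replaced by its mean over the memory. Saturday's is the flask whose J should still be rising at the end, so the reckoning is made there and the bet goes on it.

Saturday's feed runs at F = 0.500 mM s⁻¹. J cannot pass the ceiling where F equals the loss to E plus the loss to J2: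

J ceiling = 5.00 mM, so E stays below 17.5 %.

X, the limiting reagent, holds J low first. Feed against charge gives an earliest end at 20.0 s. A rough allowance for the leak to E, with J taken as just keeping pace with the feed, moves this to a nominal end at 25.4 s. That allowance leaves out the J that builds up free, so the nominal end is a mark for the reckoning and not the time at which X is gone.

From that mark J is taken to climb as a lag of constant 10.0 s, which equals the lifetime of E. Two equal lags in series, started from nothing at the nominal end, give a rough lower side, an estimate and not a strict bound:

E above 7.52 %.

Starting instead at the earliest end, with the faster constant 0.130 s⁻¹, tightens the top, though not strictly, because J need not be nothing there: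

E below 11.6 %.

The forecast names Saturday's, with 10.5 %, 2.8 %, 6.9 % and 2.8 % in the asked order, inside this bracket , on the grounds “so E is formed late”.

The simulation gives Saturday's as best, with 10.1 %, against 2.78 % for Wednesday's, 6.86 % for Thursday's and 2.78 % for Tuesday's; Saturday's value lies inside the bracket . At 40.0 s Saturday's holds J at 21.1 %, Tuesday's at 1.49 %. Divided by g, Saturday's E reads as a remembered J of 14.5 %, between the 5.99 % at 20.0 s and the 21.1 % at the end.

Tuesday's flask read at 15 s holds J at 9.98 % and falling, so g, with the memory filled to 77.7 %, gives a floor of 5.43 %. The computed E there is 10.5 %, above that floor.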